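A single first-order step cannot draw these curves: its slope falls from the first moment and its final share does not depend on the charge. Yet the alpha slope rose after the start, and at the last reading the alpha run stood at 84.1 % of its charge against 90.8 % for the epsilon run.

| flask | starting material | time |
|---|---|---|
| alpha | 0.400 M |  |
| epsilon | 1.20 M |  |
| theta | 0.400 M | 8.2 min |

| run | time / min | [target] / M |
|---|---|---|
| alpha run | 0.16 | 0.0073 |
| alpha run | 0.28 | 0.0207 |
| alpha run | 0.48 | 0.0406 |
| alpha run | 0.82 | 0.0918 |
| alpha run | 1.4 | 0.1766 |
| alpha run | 2.4 | 0.2842 |
| alpha run | 4.1 | 0.3365 |
| epsilon run | 0.16 | 0.0246 |
| epsilon run | 0.28 | 0.0707 |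
| epsilon run | 0.48 | 0.1986 |
| epsilon run | 0.82 | 0.5327 |
| epsilon run | 1.4 | 0.9621 |
| epsilon run | 2.4 | 1.0845 |
| epsilon run | 4.1 | 1.0891 |

(scatter of a reading: 0.002 M)

- Overall: starting material -> target.
- Constant volume, constant temperature.
- An order is taken over about fifteen percent of the charge, up and down.

- the power of [starting material] that the first rate follows, about the charge of the alpha run; measure it at two percent of starting material made into target (one fixed amount of target, the same in the runs compared)
- target in the theta run at 8.2 min, as a share of the starting material charged

1. Start. From nothing to 0.0207 M, the alpha run's mean slope was 0.0739 M min⁻¹. From nothing to a similar 0.0246 M, the epsilon run's was 0.154 M min⁻¹. Both chords span the two-percent mark, so I took 0.667 as the power, though it spans the whole step between the charges.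

2. Knee. Between 0.48 min and 0.82 min, the alpha slope reached 0.151 M min⁻¹, twice its opening chord. This is a lag (induction period).

3. Crossing. By straight lines between readings, the alpha run crossed 0.200 M at 1.62 min.

4. Level. I supposed that the amount missing at the end had been lost at a first-order pace from whatever had not yet turned. The epsilon run missed 0.111 M, and the area between its level and its curve, by chords, was 60.1 M·s. Missing amount over area is the loss constant, 0.111 min⁻¹.

5. Theta. This flask has the alpha charge, so it follows the alpha curve, whose area beneath is 52.0 M·s. Requiring charge minus level to equal the loss constant times the area between level and curve gave a level of 0.341 M, or 85.3 %. The last alpha reading stood 0.00463 M below it, so I took that level for 8.2 min.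

The forecast gave 1.1 and 88 %, saying “This looks autocatalytic”, and both stand above my figures. The flask gave 0.73 and 84.6 %.

    starting material ⇌ intermediate (0.8820 min⁻¹, 3.726 min⁻¹)
    intermediate → target (2.034 min⁻¹)
    starting material → decomposed substrate (0.1248 min⁻¹)
    starting material + target → 2 target (3.300 M⁻¹ min⁻¹)

The simulated theta run without the loss to decomposed substrate reaches >99.9 % against 84.6 %, so that loss is the reason for the shortfall. The theta shortfall of 0.0615 M, divided by my loss constant as read from the epsilon readings, gives an estimated area of 33.2 M·s between level and curve, and that estimate carries the error of the reading. The simulated theta run without the conversion of starting material and target into two target gives 68.4 %.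

(The earlier runs and the new flask were generated by integration with constants of no real substance, and the scatter is random.)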